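**Retrosynthetic overview**
1. The target acid comes from its ethyl ester (acid hydrolysis last). The ester comes from a secondary carbinol by radical deoxygenation.
2. Key disconnection is the lactone C3–CH(OH) bond. It is made by aldol addition of the lithium enolate of (R)-4-(3,4-dimethoxybenzyl)butyrolactone to ethyl 4-formyl-2-pyrone-6-carboxylate, and the C4 substituent directs trans.
3. The pyrone comes from a γ-selective (vinylogous) Claisen condensation of ethyl 3-methylbut-2-enoate with diethyl oxalate, followed by HCl ring closure. The 4-CH3 is then taken to CH2Br and to CHO.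
4. The lactone comes from an Evans alkylation of the 3-(3,4-dimethoxyphenyl)propanoyl imide with tert-butyl bromoacetate, which sets C4. The auxiliary is then removed, the acid reduced with BH3, and the ring closed.
5. Ring order: the butyrolactone (step 5) and the 2-pyrone (step 7) are each closed in their own branch before the union. No ring is formed afterwards.

Assumption: the target is the (3R,4R)-trans lactone encoded in the SMILES. The carbinol centre of 23 and 24 is carried as an epimer mixture because step 13 deletes it.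

**Route**

Step 1
Reactants: 1 3-(3,4-dimethoxyphenyl)propanoic acid; 2 (S)-4-benzyl-1,3-oxazolidin-2-one
Product: 4 (S)-4-benzyl-3-[3-(3,4-dimethoxyphenyl)propanoyl]-1,3-oxazolidin-2-one, via mixed pivalic anhydride 3 (not isolated)
Conditions: PivCl, Et3N, THF, −20 °C, 1 h; then LiCl, 2, −20 °C → rt, 12 h
Reagents that add atoms: none
Why: Mixed-anhydride N-acylation, in which the LiCl-activated oxazolidinone attacks the unhindered acyl carbon of 3 and the auxiliary centre is untouched.

Step 2
Reactants: 4 N-acyl oxazolidinone; 5 tert-butyl bromoacetate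
Product: 7 tert-butyl (3R)-3-{[(4S)-4-benzyl-2-oxo-1,3-oxazolidin-3-yl]carbonyl}-4-(3,4-dimethoxyphenyl)butanoate, via sodium Z-enolate 6 (not isolated)
Conditions: NaHMDS (1.1 equiv), THF, −78 °C, 45 min; 5 (1.5 equiv), −78 → −40 °C
Reagents that add atoms: none
Why: Evans asymmetric alkylation, in which the chelated Z-enolate is shielded on one face by the benzyl group of the (S)-auxiliary, so bromoacetate enters from the other face and sets the (R) centre (future lactone C4) with dr ≥ 95:5.

Step 3
Reactants: 7 alkylated imide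
Product: 9 (2R)-4-tert-butoxy-2-(3,4-dimethoxybenzyl)-4-oxobutanoic acid, via peroxy acid 8 (not isolated)
Conditions: LiOH, 30 % H2O2, THF–H2O 3:1, 0 °C; aq Na2SO3; 1 M HCl to pH 3
Reagents that add atoms: hydrogen peroxide, OO
Why: Hydroperoxide-mediated imide cleavage, in which LiOOH attacks the exocyclic carbonyl selectively and sulfite reduces the peracid, while the tert-butyl ester and the α-centre are unaffected at 0 °C.

Step 4
Reactants: 9 succinic half-ester
Product: 10 tert-butyl (3R)-4-(3,4-dimethoxyphenyl)-3-(hydroxymethyl)butanoate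
Conditions: BH3·THF (1.5 equiv), THF, 0 °C → rt; then H2O
Reagents that add atoms: none
Why: Chemoselective borane reduction, in which the free acid is reduced through its acyloxyborane far faster than the tert-butyl ester and the stereocentre is not involved.

Step 5
Reactants: 10 hydroxy ester
Product: 11 (R)-4-(3,4-dimethoxybenzyl)dihydrofuran-2(3H)-one
Conditions: p-TsOH·H2O (10 mol %), toluene, 80 °C, 2 h
Reagents that add atoms: none
Why: Acid-catalysed 5-exo lactonisation (intramolecular transesterification) expels tert-butanol and leaves the (R) centre untouched.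

Step 6
Reactants: 12 ethyl 3-methylbut-2-enoate; 13 diethyl oxalate
Product: 15 potassium 1,6-diethoxy-4-methyl-1,6-dioxohexa-2,4-dien-2-olate, via potassium dienolate 14 (not isolated)
Conditions: KOEt (1.05 equiv), Et2O–EtOH, 0 °C → rt, 18 h; filter the yellow salt
Reagents that add atoms: potassium ethoxide, CC[O-].[K+]
Why: Vinylogous Claisen condensation, in which reversible γ-deprotonation gives the dienolate, the non-enolisable oxalate acylates its γ-carbon, and precipitation of the fully conjugated potassium enolate drives the equilibrium.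

Step 7
Reactants: 15 potassium enolate
Product: 17 4-methyl-2-oxo-2H-pyran-6-carboxylic acid, via 2-hydroxy-4-methylmuconic acid 16 (not isolated)
Conditions: conc. HCl, 95 °C, 3 h; cool to 0 °C, filter
Reagents that add atoms: water, O
Why: Acid hydrolysis, E/Z equilibration through the keto tautomer and enol lactonisation funnel the chain into the stable 2-pyrone acid.

Step 8
Reactants: 17 pyrone acid
Product: 18 ethyl 4-methyl-2-oxo-2H-pyran-6-carboxylate
Conditions: EtOH, conc. H2SO4 (cat.), reflux, 12 h
Reagents that add atoms: ethanol, CCO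
Why: Fischer esterification, which 2-pyrone acids tolerate as in the classical preparation of methyl coumalate.

Step 9
Reactants: 18 methylpyrone ester
Product: 19 ethyl 4-(bromomethyl)-2-oxo-2H-pyran-6-carboxylate
Conditions: NBS (1.05 equiv), AIBN (5 mol %), PhCF3, reflux, 3 h
Reagents that add atoms: N-bromosuccinimide, O=C1CCC(=O)N1Br
Why: Wohl–Ziegler radical bromination, in which the 4-methyl group holds the only allylic-type C–H bonds and the electron-poor ring resists ionic bromination.

Step 10
Reactants: 19 bromomethylpyrone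
Product: 21 ethyl 4-formyl-2-oxo-2H-pyran-6-carboxylate, via alkoxyammonium bromide 20 (not isolated)
Conditions: NMO (4 equiv), 4 Å MS, MeCN, 0 °C → rt, 3 h
Reagents that add atoms: N-methylmorpholine N-oxide, C[N+]1([O-])CCOCC1
Why: N-oxide (Kornblum-type) oxidation, in which the N-oxide oxygen displaces the activated bromide by SN2 and the salt then fragments by E2 to the aldehyde under near-neutral, non-aqueous conditions.

Step 11 (key union)
Reactants: 11 (R)-lactone; 21 formylpyrone ester
Product: 23 ethyl 4-{[(3S,4R)-4-(3,4-dimethoxybenzyl)-2-oxotetrahydrofuran-3-yl](hydroxy)methyl}-2-oxo-2H-pyran-6-carboxylate (both carbinol epimers), via lithium enolate 22 (not isolated)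
Conditions: 11, LiHMDS (1.05 equiv), THF, −78 °C, 45 min; 21 (1.15 equiv, dried by toluene azeotrope) in THF, −78 °C, 30 min; AcOH/THF quench at −78 °C
Reagents that add atoms: none
Why: Intermolecular aldol addition, in which the enolate adds to the non-enolisable, very electrophilic formyl group faster than to the pyrone ring, and the C4 benzyl group forces attack on the opposite face so that C3 is set trans (labelled 3S only because of CIP priorities), while the carbinol centre forms unselectively and is removed later.

Step 12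
Reactants: 23 aldol adduct
Product: 24 O-{[(3S,4R)-4-(3,4-dimethoxybenzyl)-2-oxotetrahydrofuran-3-yl][6-(ethoxycarbonyl)-2-oxo-2H-pyran-4-yl]methyl} O-phenyl carbonothioate (both epimers)
Conditions: PhOC(S)Cl (1.5 equiv), pyridine (3 equiv), DMAP (10 mol %), CH2Cl2, 0 °C → rt
Reagents that add atoms: O-phenyl chlorothionoformate, S=C(Cl)Oc1ccccc1
Why: DMAP-catalysed O-thioacylation of the only hydroxyl group, using bases too weak to cause retro-aldol, β-elimination or epimerisation.

Step 13
Reactants: 24 thionocarbonate
Product: 25 ethyl 4-{[(3R,4R)-4-(3,4-dimethoxybenzyl)-2-oxotetrahydrofuran-3-yl]methyl}-2-oxo-2H-pyran-6-carboxylate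
Conditions: n-Bu3SnH (2 equiv, 0.15 M), AIBN (0.2 equiv), degassed toluene, 80 °C, 1–2 h
Reagents that add atoms: none
Why: Barton–McCombie deoxygenation, in which stannyl radical addition to C=S and fragmentation give a pyrone-stabilised radical that abstracts H from the stannane, C3 and C4 are spectators (the C3 label returns to R by CIP only), and any 3H-pyranone tautomer reverts to the pyrone.

Step 14
Reactants: 25 ethyl ester
Product: 26 4-{[(3R,4R)-4-(3,4-dimethoxybenzyl)-2-oxotetrahydrofuran-3-yl]methyl}-2-oxo-2H-pyran-6-carboxylic acid (target)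
Conditions: 3 M HCl–1,4-dioxane 1:1, 85 °C, 8 h
Reagents that add atoms: water, O
Why: Acid-catalysed ester hydrolysis under the kind of hot aqueous HCl in which 2-pyrone-6-carboxylic acids are themselves formed, so the pyrone, the γ-lactone (closed under acid), the aryl methyl ethers and the thermodynamically preferred trans arrangement all survive.

**Compound list**
1 | 3-(3,4-dimethoxyphenyl)propanoic acid | COc1ccc(CCC(=O)O)cc1OC | starting material
2 | (S)-4-benzyl-1,3-oxazolidin-2-one | O=C1N[C@@H](Cc2ccccc2)CO1 | starting material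
3 | 3-(3,4-dimethoxyphenyl)propanoic pivalic anhydride (not isolated) | COc1ccc(CCC(=O)OC(=O)C(C)(C)C)cc1OC | intermediate
4 | (S)-4-benzyl-3-[3-(3,4-dimethoxyphenyl)propanoyl]-1,3-oxazolidin-2-one | COc1ccc(CCC(=O)N2[C@@H](Cc3ccccc3)COC2=O)cc1OC | intermediate
5 | tert-butyl bromoacetate | CC(C)(C)OC(=O)CBr | starting material
6 | sodium (Z)-enolate of 4 (not isolated) | COc1ccc(C/C=C(\[O-])N2[C@@H](Cc3ccccc3)COC2=O)cc1OC.[Na+] | intermediate
7 | tert-butyl (3R)-3-{[(4S)-4-benzyl-2-oxo-1,3-oxazolidin-3-yl]carbonyl}-4-(3,4-dimethoxyphenyl)butanoate | COc1ccc(C[C@H](CC(=O)OC(C)(C)C)C(=O)N2[C@@H](Cc3ccccc3)COC2=O)cc1OC | intermediate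
8 | (2R)-4-tert-butoxy-2-(3,4-dimethoxybenzyl)-4-oxobutaneperoxoic acid (not isolated) | COc1ccc(C[C@H](CC(=O)OC(C)(C)C)C(=O)OO)cc1OC | intermediate
9 | (2R)-4-tert-butoxy-2-(3,4-dimethoxybenzyl)-4-oxobutanoic acid | COc1ccc(C[C@H](CC(=O)OC(C)(C)C)C(=O)O)cc1OC | intermediate
10 | tert-butyl (3R)-4-(3,4-dimethoxyphenyl)-3-(hydroxymethyl)butanoate | COc1ccc(C[C@H](CC(=O)OC(C)(C)C)CO)cc1OC | intermediate
11 | (R)-4-(3,4-dimethoxybenzyl)dihydrofuran-2(3H)-one | COc1ccc(C[C@H]2COC(=O)C2)cc1OC | intermediate
12 | ethyl 3-methylbut-2-enoate | CCOC(=O)C=C(C)C | starting material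
13 | diethyl oxalate | CCOC(=O)C(=O)OCC | starting material
14 | potassium 1-ethoxy-3-methylbuta-1,3-dien-1-olate (not isolated) | C=C(C)C=C([O-])OCC.[K+] | intermediate
15 | potassium 1,6-diethoxy-4-methyl-1,6-dioxohexa-2,4-dien-2-olate (alkene geometry not fixed) | CCOC(=O)C([O-])=CC(C)=CC(=O)OCC.[K+] | intermediate
16 | 2-hydroxy-4-methylhexa-2,4-dienedioic acid (not isolated) | OC(=O)C(O)=CC(C)=CC(=O)O | intermediate
17 | 4-methyl-2-oxo-2H-pyran-6-carboxylic acid | Cc1cc(C(=O)O)oc(=O)c1 | intermediate
18 | ethyl 4-methyl-2-oxo-2H-pyran-6-carboxylate | CCOC(=O)c1cc(C)cc(=O)o1 | intermediate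
19 | ethyl 4-(bromomethyl)-2-oxo-2H-pyran-6-carboxylate | CCOC(=O)c1cc(CBr)cc(=O)o1 | intermediate
20 | 4-{[6-(ethoxycarbonyl)-2-oxo-2H-pyran-4-yl]methoxy}-4-methylmorpholin-4-ium bromide (not isolated) | CCOC(=O)c1cc(CO[N+]2(C)CCOCC2)cc(=O)o1.[Br-] | intermediate
21 | ethyl 4-formyl-2-oxo-2H-pyran-6-carboxylate | CCOC(=O)c1cc(C=O)cc(=O)o1 | intermediate
22 | lithium enolate of 11 (not isolated) | COc1ccc(C[C@H]2COC([O-])=C2)cc1OC.[Li+] | intermediate
23 | ethyl 4-{[(3S,4R)-4-(3,4-dimethoxybenzyl)-2-oxotetrahydrofuran-3-yl](hydroxy)methyl}-2-oxo-2H-pyran-6-carboxylate, both carbinol epimers | COc1ccc(C[C@H]2COC(=O)[C@@H]2C(O)c2cc(C(=O)OCC)oc(=O)c2)cc1OC | intermediate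
24 | O-phenyl thionocarbonate of 23, both epimers | COc1ccc(C[C@H]2COC(=O)[C@@H]2C(OC(=S)Oc2ccccc2)c2cc(C(=O)OCC)oc(=O)c2)cc1OC | intermediate
25 | ethyl 4-{[(3R,4R)-4-(3,4-dimethoxybenzyl)-2-oxotetrahydrofuran-3-yl]methyl}-2-oxo-2H-pyran-6-carboxylate | COc1ccc(C[C@H]2COC(=O)[C@@H]2Cc2cc(C(=O)OCC)oc(=O)c2)cc1OC | intermediate
26 | 4-{[(3R,4R)-4-(3,4-dimethoxybenzyl)-2-oxotetrahydrofuran-3-yl]methyl}-2-oxo-2H-pyran-6-carboxylic acid | COc1ccc(C[C@H]2COC(=O)[C@@H]2Cc2cc(C(=O)O)oc(=O)c2)cc1OC | target

**Totals**
Total steps: 14. Longest linear sequence: 9 steps (1–5, then 11–14). The pyrone branch (6–10, then 11–14) is equally long.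

**Three steps most likely to fail**

Step 11. The hard enolate 22 could add to the ring or to the ester of 21 instead of the formyl group, or the aldolate could revert. The fallback sets out from 11 and comes back at 23. It replaces the anionic union with a Lewis-acid-driven one that uses a neutral, isolated nucleophile. Compound 11 is O-silylated (LDA, TBSCl, DMPU, THF, −78 °C) to tert-butyl{[(4R)-4-(3,4-dimethoxybenzyl)-4,5-dihydrofuran-2-yl]oxy}dimethylsilane F1, which is isolated by pentane extraction. F1 is then added to 21 with BF3·OEt2 in CH2Cl2 at −78 °C (Mukaiyama aldol, again anti to the C4 substituent). Work-up with dilute HCl removes silicon and gives 23.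

Step 13 (together with its preparation in step 12). The activated β-oxygenated lactone can eliminate, either by base or in a Chugaev-type process, to the conjugated alkylidene lactone. The stabilised radical may also cyclise onto the veratryl ring before it is reduced. The fallback sets out from 11 and 19 and comes back at 25, and it avoids the carbinol altogether by soft-enolate alkylation.
- Compound 11 is C-acylated (LiHMDS 2.1 equiv, Boc2O, THF, −78 °C) to tert-butyl (4R)-4-(3,4-dimethoxybenzyl)-2-oxotetrahydrofuran-3-carboxylate F2.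
- The malonate-type enolate of F2 (K2CO3, DMF, rt) is alkylated by bromide 19. This is the same kind of nucleophile used classically on such bromomethylpyrones. It gives tert-butyl (4R)-4-(3,4-dimethoxybenzyl)-3-{[6-(ethoxycarbonyl)-2-oxo-2H-pyran-4-yl]methyl}-2-oxotetrahydrofuran-3-carboxylate F3.
- TFA in CH2Cl2 at 0 °C gives (4R)-4-(3,4-dimethoxybenzyl)-3-{[6-(ethoxycarbonyl)-2-oxo-2H-pyran-4-yl]methyl}-2-oxotetrahydrofuran-3-carboxylic acid F4.
- F4 decarboxylates in toluene at 110 °C. The enol ketonises to the more stable trans lactone 25, and any cis isomer is removed by chromatography.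

Step 10. The amine and N-oxide can quaternise 19 or attack the pyrone, and the aldehyde may hydrate or degrade. The fallback sets out from 18 and comes back at 21. It is a direct Riley allylic C–H oxidation of the 4-methyl group (SeO2 1.5 equiv, xylene or dioxane, reflux), as used for 4-methylcoumarin to coumarin-4-carbaldehyde. It bypasses the bromide and all nitrogen nucleophiles and makes no new compound (F0).

**Further compounds**
F1 | step 11 | tert-butyl{[(4R)-4-(3,4-dimethoxybenzyl)-4,5-dihydrofuran-2-yl]oxy}dimethylsilane | COc1ccc(C[C@H]2COC(O[Si](C)(C)C(C)(C)C)=C2)cc1OC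
F2 | step 13 | tert-butyl (4R)-4-(3,4-dimethoxybenzyl)-2-oxotetrahydrofuran-3-carboxylate (C3 epimerisable) | COc1ccc(C[C@H]2COC(=O)C2C(=O)OC(C)(C)C)cc1OC
F3 | step 13 | tert-butyl (4R)-4-(3,4-dimethoxybenzyl)-3-{[6-(ethoxycarbonyl)-2-oxo-2H-pyran-4-yl]methyl}-2-oxotetrahydrofuran-3-carboxylate (C3 configuration immaterial) | COc1ccc(C[C@H]2COC(=O)C2(Cc2cc(C(=O)OCC)oc(=O)c2)C(=O)OC(C)(C)C)cc1OC
F4 | step 13 | (4R)-4-(3,4-dimethoxybenzyl)-3-{[6-(ethoxycarbonyl)-2-oxo-2H-pyran-4-yl]methyl}-2-oxotetrahydrofuran-3-carboxylic acid (C3 configuration immaterial) | COc1ccc(C[C@H]2COC(=O)C2(Cc2cc(C(=O)OCC)oc(=O)c2)C(=O)O)cc1OC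
F0 | step 10 | none | none
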